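All runs were computed with constants of no real substance, noise included.

Maple and elm, two earlier runs at 1.5 equiv of reagent in the second phase, each rise to a highest reading and then sink. The flask asked about has more protic impurity than either and is read later than either.

the same everywhere: substrate 0.12 M
- maple: reagent in the second phase 1.5 equiv; protic impurity 1.2 mM; run made earlier
- elm: reagent in the second phase 1.5 equiv; protic impurity 1.8 mM; run made earlier
- cedar: reagent in the second phase 3 equiv; protic impurity 2.4 mM; run made earlier
- flask: reagent in the second phase 1.50 equiv; protic impurity 2.40 mM; time 25 min; volume of the second phase over the first 1.0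

| run | time / min | target / % |
|---|---|---|
| maple | 1.00 | 0.9 |
| maple | 3.00 | 5.3 |
| maple | 6.00 | 12.0 |
| maple | 8.00 | 15.1 |
| maple | 12.0 | 18.3 |
| maple | 15.0 | 18.0 |
| maple | 20.0 | 16.9 |
| elm | 1.50 | 0.4 |
| elm | 2.50 | 4.7 |
| elm | 4.00 | 7.7 |
| elm | 6.00 | 14.3 |
| elm | 8.00 | 13.8 |
| elm | 12.0 | 17.8 |
| elm | 20.0 | 14.3 |
| cedar | 4.00 | 14.8 |
| cedar | 8.00 | 21.9 |
| cedar | 12.0 | 21.3 |
| cedar | 15.0 | 20.0 |
| cedar | 20.0 | 17.0 |

(standard deviation of a reading: 1 percentage point)

- in the second phase: reagent in the second phase; everything else is in the first
- charges count per volume of the first phase; a concentration in a rate is the amount of a species over the volume of its own phase; every rate counts per litre of the first phase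
- the earlier runs hold the two phases in the same ratio of volumes as the flask asked about

- Tuesday's: doubling the transfer coefficient of the reagent in the second phase, all else as stated
- Sunday's: doubling the amount of reagent in the second phase, all else as stated

- how much target there is at 25 min, in percent of the substrate charged
- the change that raises the amount of target at 25 min, in percent of the substrate charged most ("none" if none brings more than 2 percentage points) (Tuesday's / Sunday's / none)
- amount of target at 25 min, in percent of the substrate charged, after Sunday's

Two chemists dispute this flask. The first holds that supply of reagent rules. Cedar, with twice the reagent of maple and twice its protic impurity, had a highest reading of 21.9% against 18.3% in maple. That lead of 3.6 percentage points is more than the 2 points required, so she expects Sunday's to win.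

The second holds that by 25 min target is fading, and she treats the last stretch as a small correction to a reading in hand. Summing maple and elm between 12.0 min and 20.0 min gives 0.0182 /min for the fade, the fraction of target lost per minute past the peak, taken as a pseudo-first-order constant. The impurity is a smaller correction still: taken one for one, it can remove 1.33% of the reagent charged, hardly any, less than the fraction the fade takes off below. So she starts from the mean reading at 20.0 min, 15.6%, and my own reckoning follows hers. The fade over the remaining 5.00 min takes off 9.10% of that and leaves 14.2%. Cedar's readings give a fade of 0.0282 /min, faster than the pair's, which takes its 17.0% to 14.8%, a gain of 0.60 points, less than the 2 points required.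

The forecast sides with her: 15.2% (13.2% to 17%), 14.3% after Sunday's (12.5% to 15.8%), and best none, since “the run is past the peak, so faster supply doesn't help”. Its first number stands above mine and its second below mine.

The flask gives 14.7%, and 12.9% after Sunday's, so the best change is none: Tuesday's moves target by −0.66 points and Sunday's by −1.8 points.

    target ⇌ isomer of the product (K = 10.0, k = 1.65 × 10⁻⁴ /s)
    reagent in the reaction phase + target → over-reacted product (k = 0.0295 /M/s)
    reagent in the reaction phase + protic impurity → quenched reagent (k = 0.282 /M/s)
    substrate + reagent in the reaction phase ⇌ target (K = 9.97 /M, k = 0.0236 /M/s)
    reagent in the reaction phase ⇌ reagent in the second phase, rate k5*([reagent in the reaction phase] - [reagent in the second phase]/K5) per volume of the first phase (partition coefficient = 1.82, kL = 0.00290 /s)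

The supply view keeps the early stretch, where cedar read 21.9% at 8.00 min against 15.1% in maple. The fade's 14.2% lies 0.50 points below this flask. Carried on to the neighbour, the same flask read at 1.0 h, the fade takes 14.7% down to 7.77%. That neighbour holds 39.1% over-reacted product and 8.02% target.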